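Follow the catalyst rather than the substrate through these flasks.

    substrate + free catalyst → catalyst intermediate A (k1 = 989 M⁻¹ s⁻¹)
    2 catalyst intermediate B → spent catalyst (k2 = 53.9 M⁻¹ s⁻¹)
    catalyst intermediate B ⇌ by-product + catalyst intermediate C (K3 = 0.0096 M, k3 = 0.152 s⁻¹)
    reagent + catalyst intermediate A → catalyst intermediate B (k4 = 17.3 M⁻¹ s⁻¹)
    catalyst intermediate C → free catalyst + product (k5 = 0.140 s⁻¹)

| setting | epsilon | delta | theta | zeta |
|---|---|---|---|---|
| substrate | 20 mM | 20 mM | 20 mM (fed, over 6.40 h) | 20 mM |
| reagent | 0.600 equiv | 0.600 equiv | 0.600 equiv | 0.600 equiv (fed, over 6.40 h) |
| free catalyst | 0.2 mol% | 0.2 mol% | 0.2 mol% | 0.2 mol% |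
| time | 8.0 h |  | 8.0 h | 8.0 h |
| remark | a closed flask charged with all of it at once and left for 8.0 h | a single well-mixed tank run continuously and read at steady state, 8.0 h in it on average | all but substrate at the start; substrate goes in evenly over 6.40 h, the run ends at 8.0 h | all but reagent at the start; reagent goes in evenly over 6.40 h, the run ends at 8.0 h |

- the set-up with the highest amount of product at the outlet or at the end, in percent of the substrate put in ("none" if the first two lie within 2 percentage points) (epsilon / delta / theta / zeta / none)
- amount of product at the outlet or at the end, in percent of the substrate put in, epsilon
- amount of product at the outlet or at the end, in percent of the substrate put in, delta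
- amount of product at the outlet or at the end, in percent of the substrate put in, theta
- amount of product at the outlet or at the end, in percent of the substrate put in, zeta

- in percentages every species weighs as the substrate in it: one spent catalyst counts as two
- for a step with 2 of a species take k times the square, and two of it per event
- the stated concentrations are those of everything mixed, before any reaction; amounts are the same in each set-up
- the feed brings no volume worth counting
- run time (epsilon): 8.0 h

The concentration to find is [catalyst intermediate B]: product passes through it at first order, while catalyst dies through it at second order. Let b be the share of working catalyst (free catalyst and intermediates A, B and C together) standing as B, which is the stay as B over the time of one round. Free catalyst waits 0.0506 s at full substrate, far shorter than the 7.14 s stay as C, so it is dropped. Take by-product at half of the 12.0 mM reagent charge; its return on C stretches the stay as B to 11.0 s. Intermediate A waits on reagent, a pseudo-first-order step: 9.63 s in epsilon with reagent assumed at half its charge, 19.3 s in zeta with reagent assumed at a quarter. So b is 0.397 in epsilon and 0.295 in zeta.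

From the 0.0400 mM charge, pairing takes working catalyst to half in 0.409 h in epsilon and 0.741 h in zeta. The run of epsilon holds 19.6 of these times and the run of zeta 10.8. This catalyst-death number G, run time over half-time, says what survives: one part in one plus G. Product is then the round time over twice the pairing constant times the squared stay as B, multiplied by the logarithm of one plus G. Loading enters under the logarithm, not in the factor in front. That gives 6.40 mM in epsilon and 7.03 mM in zeta, or 32.0 % and 35.2 %. One number is not enough: zeta has the smaller G, and the larger product, so the factor in front counts too.

The forecast gives 37.9 %, 37.7 %, 40.8 % and 45 % in recipe order, the last higher than the reckoned zeta figure, and names zeta best: “low reagent keeps B low throughout”.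

The simulation gives 38.0 %, 37.6 %, 41.8 % and 46.3 %, so zeta leads, and the reckoned zeta figure fell short. In zeta 87.3 % of the catalyst charged stands as spent catalyst after 8.00 h, leaving 12.7 % in working forms, against 8.47 % reckoned from G.

With b and the factor in front held, the neighbour of zeta with 0.34 mol% free catalyst has G raised to 18.4, and the logarithm carries 46.3 % to an estimated 55.6 %. That neighbour gives 55.6 %.

The numbers were set for the occasion; the result is computed.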